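## Structural features

Hernanol is an α,β-dibenzyl-γ-butyrolactone lignan. Its only non-aromatic ring is the lactone (O1, C2 carbonyl, C3, C4, C5), with a 3,4,5-trimethoxybenzyl group on C3 and a 4-hydroxy-3-methoxybenzyl group on C4. The two stereocentres C3 and C4 are adjacent, both R, and their benzyl groups are trans. C3 is α to the carbonyl, can be epimerised and prefers the trans arrangement, so it can be set last. C4 cannot be epimerised and is surrounded by three carbon substituents that differ little (C3, the ring carbon C5 and the benzylic CH2), so making it in absolute form is the real difficulty. Fragile points are the lactone (bases, nucleophiles, acyl migration while a free CH2OH sits on C4), the free phenol, and two electron-rich arenes open to Friedel–Crafts attack by any carbocation. The key step exploits the two CH2 arms on C4 (C5 and the benzylic carbon): C4 and these arms map onto C3 and the two enantiotopic CH2 groups of a 3-substituted oxetane, while C3 and C2 of the lactone map onto the central carbon and one carboxyl carbon of a malonate attached to that oxetane.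

## Logic of the disconnections

**13 to 11.** A tert-butoxycarbonyl group is put back on C3 (the C3–H bond of 13 stands for a C3–carboxyl bond) and the phenol is masked as its tert-butyl carbonate. C3 is the one centre that can be made last: an α-carboxy lactone decarboxylates through a planar enol, and protonation, backed by thermodynamics, gives the trans lactone whatever C3 was before. The gain is that C3 needs no control upstream and that ester and carbonate fall in one acid operation, through 12, with no separate deprotection. The forward step must intercept tert-butyl cations before they alkylate the arenes and must decarboxylate 12 cleanly.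

**11 to 8 + 10.** The bond between the guaiacyl ring and its benzylic carbon is cut. That carbon is the arm left outside the lactone by the ring expansion, so the phenolic arene becomes a simple aryl bromide that enters late and convergently. The forward step must join a β-branched primary alkyl iodide to an aryl bromide without base or hard nucleophiles, since 8 holds a lactone and an ester. A nickel-catalysed reductive coupling of the two halides meets this and does not touch C4.

**10 to 9.** The O–C bond of the carbonate is cut. The carbonate removes the acidic proton for the coupling, makes the aryl bromide less electron-rich, and is preferred to a benzyl ether because it leaves in the same acid step as the ester. If it is partly lost during the coupling, the material still converges on 13.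

**8 to 7.** The C–I bond is exchanged for the C–O bond of a primary alcohol, because 7 is what the ring expansion delivers. The forward activation must be fast and nearly neutral: a free CH2OH on C4 can shift the acyl group between the two CH2O arms, which would invert C4, or attack the remaining ester.

**7 to 6 (key).** The O1–C5 bond is cut and the oxygen of the CH2OH arm is joined to C5 instead, which restores an oxetane; the acyl oxygen regains its tert-butyl group. This turns the non-epimerisable centre C4 into the prochiral C3 of an oxetane. Compound 6 is achiral, with two enantiotopic CH2 groups and two equivalent esters, so the ring and both stereocentres vanish in one move. The forward step needs a chiral acid that activates the oxetane and tells its CH2 groups apart, an ester oxygen that reaches a CH2 group through a five-membered transition state, and a product that does not react further. The design of 6 is kept with two identical tert-butyl esters: the malonate carbon is then no stereocentre, two carbonyl oxygens are available, and the tertiary alkyl group can leave as isobutene.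

**6 to 4 + 5.** The bond between the future C3 and its benzylic carbon is cut. This is a malonate alkylation that builds the quaternary carbon with no stereochemical consequence. The only demand is that the tertiary enolate of 4 is alkylated cleanly; the oxetane oxygen is γ to the carbanion and cannot be eliminated.

**4 to 3 to 1 + 2.** The bond between the oxetane C3 and the malonate carbon is cut by way of alkene 3: condensation of ketone 1 with 2, then conjugate reduction. This reaches two inexpensive commercial compounds. The forward demand is a condensation strong enough for a hindered malonate but gentle to an oxetane, and a hydride that spares the esters.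

## Other disconnections considered

**Alternative 1:** The cut removes both benzylic attachments of the ring, the C4–benzylic carbon bond and the C3–benzylic carbon bond, and leaves the chiral alkoxybutenolide (5R)-5-[(1R,2S,5R)-menthyloxy]furan-2(5H)-one A2.
- Forward step: the lithium anion of the aryl dithiane A3 would add to C4 of A2 anti to the menthyloxy group. The lactone enolate would then be benzylated at C3, anti to the new C4 substituent, by a benzylic halide such as 5, giving A1 in one flask with no ring closure.
- In favour: two skeletal bonds and both stereocentres arise together. Relative and absolute configuration follow from substrate control by a cheap auxiliary in a long-established reaction class. On predictability of the stereochemical outcome this plan is the better of the two.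
- Against: the auxiliary is stoichiometric and A2 must be secured as a single C5 epimer. The step needs cryogenic organolithium chemistry. A1 still carries an acetal at C5 and a dithiane at the benzylic carbon, so reductive removal of the auxiliary with relactonisation and a desulfurisation over Raney Ni must follow, with sulfur waste and excess nickel.
- Comparison: the chosen plan reaches C4 from an achiral precursor with a catalytic amount of chiral material and leaves nothing to excise. Mechanistically it depends on catalyst control of uncertain level, where A1 rests on a dependable substrate bias. In step count the two are about equal, with Alternative 1 somewhat shorter in its longest linear sequence.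

**Alternative 2:** Three bonds are cut, C4–benzylic carbon, C3–C2 and C2–O1, taking the skeleton back to the butynol A5, the benzylic Grignard reagent A6 and a one-carbon electrophile.
- Forward step: the magnesium alkoxide of A5 would direct a CuI-catalysed anti carbomagnesiation by A6, placing the new benzyl group on C4 and magnesium on C3 within a five-membered chelate. Carboxylation of that alkenylmagnesium and acidification would close the butenolide A4.
- In favour: the whole carbon skeleton and the lactone ring appear in one flask from two simple achiral pieces. In step economy up to the skeleton this plan is clearly the better one, and its key step is mechanistically at least as well founded as the chosen one.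
- Against: A4 is achiral, so neither C3 nor C4 is set. What remains is an enantioselective reduction of a tetrasubstituted butenolide alkene with no directing group, then epimerisation of C3 from cis to trans; no dependable catalyst can be named for that with confidence. A6 is also an electron-rich benzylic Grignard reagent prone to Wurtz-type homocoupling.
- Comparison: the stereochemical problem is only postponed to a hard substrate class, whereas the chosen plan sets C4 in the same event that builds the lactone.

**Alternative 3:** The cut goes through the C3–C4 bond and the bond between the guaiacyl ring and its benzylic carbon, giving the styrenylboronic ester A8, vinyllithium A10 and the aryl triflate A9.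
- Forward step: A8 and A10 would form a boron ate complex. Under Pd(OAc)2 with a chiral ferrocenyl diphosphine of the Mandyphos type, the arylpalladium species from A9 would trigger a 1,2-shift of the styrenyl group from boron to the vinyl α-carbon while the aryl group goes to the vinyl terminus. This would give the α-chiral allylboronate A7 without ring closure.
- In favour: it is catalytic and enantioselective, makes two carbon–carbon bonds and C4 in one step, and leaves a stereoretentive C–B handle. In skeletal bonds per key step it is the better; in its reliance on catalyst control it is the equal of the chosen plan.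
- Against: A7 contains neither C5 nor C2. A one-carbon homologation of the C–B bond with oxidation must follow, and then a carbonylative lactonisation that must place the carbonyl carbon on C3 and not on the benzylic carbon (five- versus six-membered lactone). The ate complex carries two alkenyl groups and palladium must engage only the unsubstituted one. The electron-rich triflate A9 itself needs several steps.
- Comparison: the route would be longer and would carry a second uncertain regiochemical step after the key step, whereas the chosen key step delivers the complete lactone with its oxygen pattern in place.

Key step: step 4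

Assumption 1: the sense of induction of the phosphoric acid on 6 cannot be predicted with confidence; the catalyst enantiomer that gives 7 as drawn would be chosen from the sense shown by the first run.

Assumption 2: 7, 8, 11 and 12 are drawn as the C3 epimer with the trimethoxybenzyl group trans to the C4 substituent; the other C3 epimer is expected alongside and is carried on, because C3 is reset in step 8.

Assumption 3: 3,4,5-trimethoxybenzyl chloride (5) is taken as a purchasable reagent, which saves a separate halogenation of the benzylic alcohol.

Remark: the C4 descriptor changes from S in 7 to R in 8, 11, 12 and 13 with no change in spatial arrangement, only through the priorities of the two CH2 arms.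

## Steps

Step 1
Reactants: 1 oxetan-3-one; 2 di-tert-butyl malonate
Product: 3 di-tert-butyl 2-(oxetan-3-ylidene)malonate
Conditions: TiCl4 (2 equiv), pyridine (4 equiv), THF, 0 °C → rt
Reagents that add atoms: none
Why: Knoevenagel condensation under TiCl4–pyridine: the titanium enolate of 2 adds to the strained, highly electrophilic ketone and the aldolate is dehydrated by pyridine; the amine buffers HCl, so the oxetane and the tert-butyl esters should survive at 0 °C.

Step 2
Reactants: 3 di-tert-butyl 2-(oxetan-3-ylidene)malonate
Product: 4 di-tert-butyl 2-(oxetan-3-yl)malonate
Conditions: NaBH4, EtOH/THF, 0 °C; aq. NH4Cl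
Reagents that add atoms: none
Why: Conjugate (1,4) hydride reduction of an alkylidene malonate; hydride adds to the oxetane carbon of the doubly activated alkene and the enolate is protonated on work-up, while tert-butyl esters and the oxetane are inert to NaBH4.

Step 3
Reactants: 4 di-tert-butyl 2-(oxetan-3-yl)malonate; 5 3,4,5-trimethoxybenzyl chloride
Product: 6 di-tert-butyl 2-(oxetan-3-yl)-2-(3,4,5-trimethoxybenzyl)malonate
Conditions: NaH, THF/DMF (5:1), 0 °C → 40 °C
Reagents that add atoms: none
Why: Malonate C-alkylation (SN2) by a reactive, electron-rich benzylic chloride builds the quaternary carbon; the sodium enolate is stable because the oxetane oxygen is γ to the carbanion, and no stereocentre arises since 6 is achiral.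

Step 4
Reactants: 6 di-tert-butyl 2-(oxetan-3-yl)-2-(3,4,5-trimethoxybenzyl)malonate
Product: 7 tert-butyl (3S,4S)-4-(hydroxymethyl)-2-oxo-3-(3,4,5-trimethoxybenzyl)tetrahydrofuran-3-carboxylate
Conditions: 3,3'-bis(2,4,6-triisopropylphenyl)-1,1'-binaphthyl-2,2'-diyl hydrogen phosphate (10 mol %, the enantiomer that delivers the (4S)-lactone), toluene, 40 °C
Reagents that add atoms: none
Why: Enantioselective oxetane desymmetrisation with ring expansion: the phosphoric acid hydrogen-bonds to (or protonates) the oxetane oxygen inside its chiral pocket, and the carbonyl oxygen of one tert-butyl ester attacks one oxetane CH2 from the rear (intramolecular SN2, 5-exo-tet), forming the O1–C5 bond and closing the lactone while the other arm ends as CH2OH. The dialkoxycarbenium ion so formed loses its tert-butyl group as isobutene, the phosphate taking the proton, which makes the step irreversible and returns the catalyst. The closest known reaction type is the chiral phosphoric acid-catalysed intramolecular desymmetrisation of 3-substituted oxetanes by tethered oxygen nucleophiles, joined to the acid-induced dealkylative lactonisation of tert-butyl esters onto activated carbon electrophiles; an ester carbonyl is a weaker nucleophile than a hydroxyl, so this is the demanding end of that class. C4 is set by the catalyst alone, through its choice between the two enantiotopic CH2 groups of an achiral substrate. C3 becomes stereogenic according to which of the two equivalent esters attacks; it is drawn with benzyl trans to CH2OH and is of no consequence because step 8 resets it. The step needs chemoselectivity for the ester oxygen over the C2 position of the trimethoxyphenyl ring (a Friedel–Crafts 6-exo opening to a tetralin) and over a second lactonisation of the new hydroxyl onto the remaining ester. The first is secured by the quaternary carbon, which holds two carbonyl oxygens five atoms from each CH2 group (Thorpe–Ingold compression), and by a weakly acidic catalyst that does not promote arene attack; the second is held back by moderate temperature and by stopping at full conversion.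

Step 5
Reactants: 7 tert-butyl (3S,4S)-4-(hydroxymethyl)-2-oxo-3-(3,4,5-trimethoxybenzyl)tetrahydrofuran-3-carboxylate
Product: 8 tert-butyl (3S,4R)-4-(iodomethyl)-2-oxo-3-(3,4,5-trimethoxybenzyl)tetrahydrofuran-3-carboxylate
Conditions: I2, PPh3, imidazole, CH2Cl2, 0 °C → rt
Reagents that add atoms: iodine, [I][I]
Why: Appel-type iodination: the hydroxyl becomes an alkoxyphosphonium ion that iodide displaces by SN2 at the primary carbon; no bond to C4 or C3 is touched, and removing the free hydroxyl at once closes off acyl migration between the two CH2O arms.

Step 6
Reactants: 9 4-bromo-2-methoxyphenol
Product: 10 4-bromo-2-methoxyphenyl tert-butyl carbonate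
Conditions: Boc2O, DMAP (cat.), MeCN, rt
Reagents that add atoms: di-tert-butyl dicarbonate, CC(C)(C)OC(=O)OC(=O)OC(C)(C)C
Why: DMAP-catalysed O-acylation of a phenol; the carbonate hides the acidic proton, makes the aryl bromide less electron-rich for oxidative addition, and is cleaved later by the same acid as the ester.

Step 7
Reactants: 8 tert-butyl (3S,4R)-4-(iodomethyl)-2-oxo-3-(3,4,5-trimethoxybenzyl)tetrahydrofuran-3-carboxylate; 10 4-bromo-2-methoxyphenyl tert-butyl carbonate
Product: 11 tert-butyl (3S,4R)-4-{4-[(tert-butoxycarbonyl)oxy]-3-methoxybenzyl}-2-oxo-3-(3,4,5-trimethoxybenzyl)tetrahydrofuran-3-carboxylate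
Conditions: NiI2 (10 mol %), 4,4'-di-tert-butyl-2,2'-bipyridine (10 mol %), Zn dust (2 equiv), pyridine (cat.), DMA, 50 °C
Reagents that add atoms: none
Why: Nickel-catalysed reductive cross-electrophile coupling: the aryl bromide adds oxidatively to zerovalent nickel, the alkyl iodide is reduced to a primary radical that the arylnickel species captures, reductive elimination forms the C(sp3)–C(sp2) bond and zinc returns the catalyst to its low-valent state; the medium holds no strong base or nucleophile, so lactone, ester and carbonate should survive, and C4 keeps its configuration.

Step 8
Reactants: 11 tert-butyl (3S,4R)-4-{4-[(tert-butoxycarbonyl)oxy]-3-methoxybenzyl}-2-oxo-3-(3,4,5-trimethoxybenzyl)tetrahydrofuran-3-carboxylate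
Product: 13 hernanol [(3R,4R)-4-(4-hydroxy-3-methoxybenzyl)-3-(3,4,5-trimethoxybenzyl)dihydrofuran-2(3H)-one], via lactone acid 12 (not isolated)
Conditions: TFA, Et3SiH (3 equiv), CH2Cl2, 0 °C → rt; evaporate; toluene, 110 °C
Reagents that add atoms: none
Why: Acidolysis removes both tert-butyl groups (ester and aryl carbonate, the latter with loss of CO2), the silane reducing the tert-butyl cations before they can alkylate the arenes; the α-carboxy lactone 12 then decarboxylates thermally through its enol, which is protonated to give the thermodynamically preferred trans lactone (a trace of DBU would complete equilibration), so C3 becomes R while C4 stays R.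

## Compound list

1 | oxetan-3-one | O=C1COC1 | starting material
2 | di-tert-butyl malonate | CC(C)(C)OC(=O)CC(=O)OC(C)(C)C | starting material
3 | di-tert-butyl 2-(oxetan-3-ylidene)malonate | CC(C)(C)OC(=O)C(=C1COC1)C(=O)OC(C)(C)C | intermediate
4 | di-tert-butyl 2-(oxetan-3-yl)malonate | CC(C)(C)OC(=O)C(C1COC1)C(=O)OC(C)(C)C | intermediate
5 | 3,4,5-trimethoxybenzyl chloride | COc1cc(CCl)cc(OC)c1OC | starting material
6 | di-tert-butyl 2-(oxetan-3-yl)-2-(3,4,5-trimethoxybenzyl)malonate | CC(C)(C)OC(=O)C(Cc1cc(OC)c(OC)c(OC)c1)(C1COC1)C(=O)OC(C)(C)C | intermediate
7 | tert-butyl (3S,4S)-4-(hydroxymethyl)-2-oxo-3-(3,4,5-trimethoxybenzyl)tetrahydrofuran-3-carboxylate | OC[C@H]1COC(=O)[C@]1(C(=O)OC(C)(C)C)Cc1cc(OC)c(OC)c(OC)c1 | intermediate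
8 | tert-butyl (3S,4R)-4-(iodomethyl)-2-oxo-3-(3,4,5-trimethoxybenzyl)tetrahydrofuran-3-carboxylate | IC[C@H]1COC(=O)[C@]1(C(=O)OC(C)(C)C)Cc1cc(OC)c(OC)c(OC)c1 | intermediate
9 | 4-bromo-2-methoxyphenol | COc1cc(Br)ccc1O | starting material
10 | 4-bromo-2-methoxyphenyl tert-butyl carbonate | COc1cc(Br)ccc1OC(=O)OC(C)(C)C | intermediate
11 | tert-butyl (3S,4R)-4-{4-[(tert-butoxycarbonyl)oxy]-3-methoxybenzyl}-2-oxo-3-(3,4,5-trimethoxybenzyl)tetrahydrofuran-3-carboxylate | COc1cc(C[C@H]2COC(=O)[C@]2(C(=O)OC(C)(C)C)Cc2cc(OC)c(OC)c(OC)c2)ccc1OC(=O)OC(C)(C)C | intermediate
12 | (3R,4R)-4-(4-hydroxy-3-methoxybenzyl)-2-oxo-3-(3,4,5-trimethoxybenzyl)tetrahydrofuran-3-carboxylic acid | COc1cc(C[C@H]2COC(=O)[C@]2(C(=O)O)Cc2cc(OC)c(OC)c(OC)c2)ccc1O | intermediate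
13 | hernanol, (3R,4R)-4-(4-hydroxy-3-methoxybenzyl)-3-(3,4,5-trimethoxybenzyl)dihydrofuran-2(3H)-one | COc1cc(C[C@H]2COC(=O)[C@@H]2Cc2cc(OC)c(OC)c(OC)c2)ccc1O | target

## Step count and least certain steps

Total step count: 8. Longest linear sequence: 7 steps (steps 1, 2, 3, 4, 5, 7, 8); step 6 is a one-step side branch.

**Step 4 (key step).** What may go wrong: weak discrimination between the two enantiotopic CH2 groups, or slow turnover that tempts harsher conditions. The ester carbonyl has no proton for the phosphoryl oxygen of the catalyst to hold, so the two-point binding that organises hydroxyl nucleophiles in this reaction class is absent and the selection rests on the shape of the pocket alone. The carbonyl oxygen is also a modest nucleophile, and heating would bring in a racemic background, ring opening by the trimethoxyphenyl ring and a second lactonisation onto the remaining ester. Fallback (a different enantio-determining event): from 6, the oxetane would be opened intermolecularly by chloride, with HCl released slowly from Me3SiCl and a measured amount of water, under a catalyst of the same class; this is an established desymmetrisation of 3-substituted oxetanes. The catalyst enantiomer would be chosen so that chloride opens the CH2 group that the main route leaves as CH2OH, giving di-tert-butyl 2-[(2R)-1-chloro-3-hydroxypropan-2-yl]-2-(3,4,5-trimethoxybenzyl)malonate F1. Acid-catalysed lactonisation of the hydroxyl onto either ester (TsOH, CH2Cl2) would give tert-butyl (3S,4R)-4-(chloromethyl)-2-oxo-3-(3,4,5-trimethoxybenzyl)tetrahydrofuran-3-carboxylate F2 with its C3 epimer. NaI in acetone would convert it into 8, where the route is rejoined.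

**Step 7.** What may go wrong: reduction or homocoupling of the alkyl iodide outrunning the cross-coupling, because 8 is β-branched next to a quaternary carbon and the aryl partner is still fairly electron-rich. Slow capture of the primary radical would also give it time for β-scission of the C3–C4 bond (to an allyl ester with a stabilised dicarbonyl radical) and re-closure, which would erode the configuration at C4. On prolonged heating the cis ester could also displace iodide. Fallback (a polar two-stage coupling in place of the radical one): from 8, zinc insertion (Zn dust activated with Me3SiCl, LiCl, THF, 40 °C) would give the alkylzinc iodide tert-butyl (3S,4R)-4-[(iodozincio)methyl]-2-oxo-3-(3,4,5-trimethoxybenzyl)tetrahydrofuran-3-carboxylate F3. A Negishi coupling with 10 under Pd(OAc)2 and 2-dicyclohexylphosphino-2',6'-dimethoxybiphenyl in THF at rt to 50 °C would give 11, where the route is rejoined.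

**Step 1.** What may go wrong: incomplete condensation because of the bulk of the di-tert-butyl malonate, together with Lewis-acid-induced opening of the oxetane or loss of tert-butyl groups by TiCl4. Fallback (olefination and acylation, replacing steps 1 and 2): from 1, a Horner–Wadsworth–Emmons reaction with tert-butyl (diethoxyphosphoryl)acetate (NaH, THF) would give tert-butyl 2-(oxetan-3-ylidene)acetate F4. Hydrogenation (H2, palladium on carbon (Pd/C), EtOAc) would give tert-butyl 2-(oxetan-3-yl)acetate F5. C-acylation of its lithium enolate with Boc2O (LiN(iPr)2, 2 equiv, THF, −78 °C) would give the malonate 4, where the route is rejoined.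

**Step 8.** What may go wrong: alkylation of the phenol ring or the trimethoxyphenyl ring by tert-butyl cations that escape the silane, sluggish decarboxylation of the fully substituted acid at 110 °C, or incomplete trans selectivity in the protonation of the enol. Fallback (neutral pericyclic thermolysis in place of ionising acid): from 11, heating in diphenyl ether at about 180 °C should expel isobutene from the ester and the carbonate by concerted elimination, with no free cation, and decarboxylate 12 as it forms, so that 13 is reached directly. This fallback makes no new compound (entry F0). Any cis lactone would be equilibrated with catalytic DBU in either variant.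

**Step 5.** What may go wrong: attack of the cis ester carbonyl on the alkoxyphosphonium carbon (dealkylative closure of a second lactone, which gives an achiral bis-lactone), or imidazole-promoted acyl migration between the two CH2O arms before the hydroxyl is consumed, which after step 8 would amount to partial racemisation. Fallback (a sulfonate with halide exchange in the coupling flask, no isolated iodide): from 7, MsCl and Et3N in CH2Cl2 at −20 °C would give tert-butyl (3S,4R)-4-{[(methylsulfonyl)oxy]methyl}-2-oxo-3-(3,4,5-trimethoxybenzyl)tetrahydrofuran-3-carboxylate F6. F6 would be taken with 10 into the nickel coupling of step 7 with NaI (1 equiv) added, the iodide 8 forming and reacting in the flask; the route is rejoined at 11.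

## Further compounds

F1 | step 4 | di-tert-butyl 2-[(2R)-1-chloro-3-hydroxypropan-2-yl]-2-(3,4,5-trimethoxybenzyl)malonate | ClC[C@@H](CO)C(Cc1cc(OC)c(OC)c(OC)c1)(C(=O)OC(C)(C)C)C(=O)OC(C)(C)C
F2 | step 4 | tert-butyl (3S,4R)-4-(chloromethyl)-2-oxo-3-(3,4,5-trimethoxybenzyl)tetrahydrofuran-3-carboxylate | ClC[C@H]1COC(=O)[C@]1(C(=O)OC(C)(C)C)Cc1cc(OC)c(OC)c(OC)c1
F3 | step 7 | tert-butyl (3S,4R)-4-[(iodozincio)methyl]-2-oxo-3-(3,4,5-trimethoxybenzyl)tetrahydrofuran-3-carboxylate | I[Zn]C[C@H]1COC(=O)[C@]1(C(=O)OC(C)(C)C)Cc1cc(OC)c(OC)c(OC)c1
F4 | step 1 | tert-butyl 2-(oxetan-3-ylidene)acetate | CC(C)(C)OC(=O)C=C1COC1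
F5 | step 1 | tert-butyl 2-(oxetan-3-yl)acetate | CC(C)(C)OC(=O)CC1COC1
F0 | step 8 | none | none
F6 | step 5 | tert-butyl (3S,4R)-4-{[(methylsulfonyl)oxy]methyl}-2-oxo-3-(3,4,5-trimethoxybenzyl)tetrahydrofuran-3-carboxylate | CS(=O)(=O)OC[C@H]1COC(=O)[C@]1(C(=O)OC(C)(C)C)Cc1cc(OC)c(OC)c(OC)c1
A1 | alternative 1 | (3R,4R,5R)-4-[2-(4-benzyloxy-3-methoxyphenyl)-1,3-dithian-2-yl]-5-[(1R,2S,5R)-menthyloxy]-3-(3,4,5-trimethoxybenzyl)dihydrofuran-2(3H)-one | COc1cc(C3(SCCCS3)[C@H]2[C@H](O[C@@H]3C[C@H](C)CC[C@H]3C(C)C)OC(=O)[C@@H]2Cc2cc(OC)c(OC)c(OC)c2)ccc1OCc1ccccc1
A2 | alternative 1 | (5R)-5-[(1R,2S,5R)-menthyloxy]furan-2(5H)-one | O=C1C=C[C@H](O[C@@H]2C[C@H](C)CC[C@H]2C(C)C)O1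
A3 | alternative 1 | 2-(4-benzyloxy-3-methoxyphenyl)-1,3-dithiane | COc1cc(C2SCCCS2)ccc1OCc1ccccc1
A4 | alternative 2 | 4-(4-benzyloxy-3-methoxybenzyl)-3-(3,4,5-trimethoxybenzyl)furan-2(5H)-one | COc1cc(CC2=C(Cc3cc(OC)c(OC)c(OC)c3)C(=O)OC2)ccc1OCc1ccccc1
A5 | alternative 2 | 4-(3,4,5-trimethoxyphenyl)but-2-yn-1-ol | COc1cc(CC#CCO)cc(OC)c1OC
A6 | alternative 2 | (4-benzyloxy-3-methoxybenzyl)magnesium chloride | COc1cc(C[Mg]Cl)ccc1OCc1ccccc1
A7 | alternative 3 | (R,E)-2-[1-(4-benzyloxy-3-methoxyphenyl)-4-(3,4,5-trimethoxyphenyl)but-3-en-2-yl]-4,4,5,5-tetramethyl-1,3,2-dioxaborolane | COc1cc(C[C@H](/C=C/c2cc(OC)c(OC)c(OC)c2)B2OC(C)(C)C(C)(C)O2)ccc1OCc1ccccc1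
A8 | alternative 3 | (E)-4,4,5,5-tetramethyl-2-(3,4,5-trimethoxystyryl)-1,3,2-dioxaborolane | COc1cc(/C=C/B2OC(C)(C)C(C)(C)O2)cc(OC)c1OC
A9 | alternative 3 | 4-(benzyloxy)-3-methoxyphenyl trifluoromethanesulfonate | COc1cc(OS(=O)(=O)C(F)(F)F)ccc1OCc1ccccc1
A10 | alternative 3 | vinyllithium | [Li]C=C
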